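**Retrosynthetic overview**
1. Target 14 comes from its benzyl ester 13 by hydrogenolysis. Ring B of 13 is aromatised last, from a cyclohexane-1,3-dione (11) that already carries the depside ester.
2. Key disconnection: the depside C–O bond is cut on the ring-B side (C3–O), not at the hindered acyl carbon. Rh-carbenoid O–H insertion of acid 9 into 2-diazo-1,3-dione 10 installs the third ring-B oxygen and the ester in one step, with no phenol protecting groups.
3. Both halves come from one dione, 4, made by Michael–Claisen annulation of 1 and 2. Ring A is obtained from 4 by aromatisation, O-methylation and debenzylation.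
4. Ring order: the six-membered carbocycle is built once (step 1); ring A is aromatised in step 2 and ring B in step 7.

Assumption: the target has no stereocentre (it is achiral), so "single enantiomer" needs no stereocontrol; the sp3 centres of the hydroaromatic intermediates are racemic and are erased on aromatisation.

**Route**

Step 1
Reactants: 1 (E)-hept-3-en-2-one; 2 dibenzyl malonate
Product: 4 benzyl 2-hydroxy-4-oxo-6-propylcyclohex-2-ene-1-carboxylate (enol form of the 2,4-dione; racemic), via Michael adduct 3 (not isolated)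
Conditions: NaH (1.1 equiv), THF, 0 °C to reflux; then 1 M HCl
Reagents that add atoms: none
Why: Michael addition of the malonate anion to the enone, then intramolecular Claisen (Dieckmann-type) attack of the methyl-ketone enolate on one benzyl ester, is the classical dihydroresorcylate annulation; the two sp3 centres form racemic and disappear later.

Step 2
Reactants: 4 benzyl 2-hydroxy-4-oxo-6-propylcyclohex-2-ene-1-carboxylate
Product: 6 benzyl 2,4-dihydroxy-6-propylbenzoate (benzyl divarinate), via 3-bromo dione 5 (not isolated)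
Conditions: Br2 (1.0 equiv), DMF, 0 °C, then 80 °C
Reagents that add atoms: none
Why: Bromination of the dione enol at C3 followed by thermal dehydrobromination and tautomerisation is the established Br2/DMF oxidative aromatisation of 6-alkyl-dihydroresorcylates.

Step 3
Reactants: 6 benzyl 2,4-dihydroxy-6-propylbenzoate
Product: 8 benzyl 2,4-dimethoxy-6-propylbenzoate, via 4-O-methyl ether 7 (not isolated)
Conditions: MeI (4 equiv), K2CO3 (4 equiv), acetone, reflux
Reagents that add atoms: iodomethane, CI
Why: Williamson O-methylation takes the free 4-OH first and then, under prolonged reflux, the chelated 2-OH, while the benzyl ester is inert to carbonate.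

Step 4
Reactants: 8 benzyl 2,4-dimethoxy-6-propylbenzoate
Product: 9 2,4-dimethoxy-6-propylbenzoic acid
Conditions: H2 (1 atm), 10% Pd/C, EtOAc, rt
Reagents that add atoms: none
Why: Benzyl ester hydrogenolysis cleaves the O–CH2Ph bond and is therefore indifferent to the di-ortho-substituted acyl carbon.

Step 5
Reactants: 4 benzyl 2-hydroxy-4-oxo-6-propylcyclohex-2-ene-1-carboxylate
Product: 10 benzyl 3-diazo-2,4-dioxo-6-propylcyclohexane-1-carboxylate
Conditions: p-ABSA (1.05 equiv), Et3N, MeCN, 0 °C to rt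
Reagents that add atoms: 4-acetamidobenzenesulfonyl azide (p-ABSA), CC(=O)Nc1ccc(cc1)S(=O)(=O)N=[N+]=[N-]
Why: Regitz diazo transfer goes to C3, the methylene between the two ketones, which is the most acidic site and the only one with two hydrogens (C1 is a methine and cannot become a diazo carbon).

Step 6
Reactants: 10 benzyl 3-diazo-2,4-dioxo-6-propylcyclohexane-1-carboxylate; 9 2,4-dimethoxy-6-propylbenzoic acid (1.5 equiv)
Product: 11 benzyl 3-[(2,4-dimethoxy-6-propylbenzoyl)oxy]-2-hydroxy-4-oxo-6-propylcyclohex-2-ene-1-carboxylate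
Conditions: Rh2(OAc)4 (2 mol %), DCE, 80 °C, slow addition of 10 to 9 and catalyst
Reagents that add atoms: none
Why: Rh(II)-catalysed carbenoid O–H insertion of a carboxylic acid into a 2-diazo-1,3-dicarbonyl forms the ester at the carboxyl oxygen, so the steric shielding of the acyl carbon is irrelevant, and excess acid with slow addition suppresses Wolff rearrangement, dimerisation and insertion into the enol OH of the product.

Step 7
Reactants: 11 benzyl 3-[(2,4-dimethoxy-6-propylbenzoyl)oxy]-2-hydroxy-4-oxo-6-propylcyclohex-2-ene-1-carboxylate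
Product: 13 benzyl 3-[(2,4-dimethoxy-6-propylbenzoyl)oxy]-2,4-dihydroxy-6-propylbenzoate, via bromo acyloxy dione 12 (not isolated)
Conditions: NBS (1.0 equiv), DMF, −20 to 0 °C; then Li2CO3 (2 equiv), 60 °C
Reagents that add atoms: none
Why: Proposed new method: the enol of 11 is brominated at C3, its only enol carbon, and the tertiary α-bromo-α-acyloxy dione 12 then loses HBr in a vinylogous 1,4-sense (enolisation towards C5 or C1, bromide leaving from C3 assisted by the acyloxy oxygen, loss of H-6) to the dienone tautomer that aromatises irreversibly; the closest known reaction type is the halogenation–dehydrohalogenation aromatisation of 3-alkyl-2,4-dioxocyclohexanecarboxylates to 3-alkyl-2,4-dihydroxybenzoates (and step 2), and low-temperature NBS followed by Li2CO3 keeps free Br2/HBr away from the dimethoxyarene and the product resorcinol.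

Step 8
Reactants: 13 benzyl 3-[(2,4-dimethoxy-6-propylbenzoyl)oxy]-2,4-dihydroxy-6-propylbenzoate
Product: 14 3-[(2,4-dimethoxy-6-propylbenzoyl)oxy]-2,4-dihydroxy-6-propylbenzoic acid (CNP0211929.0)
Conditions: H2 (1 atm), 10% Pd/C, EtOAc, rt
Reagents that add atoms: none
Why: Hydrogenolysis removes only the benzyl ester; the hindered aryl (depside) ester is stable to H2/Pd and neutral conditions avoid acyl migration to the neighbouring phenols.

**Compound list**
1 | (E)-hept-3-en-2-one | CCC/C=C/C(C)=O | starting material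
2 | dibenzyl malonate | O=C(CC(=O)OCc1ccccc1)OCc1ccccc1 | starting material
3 | dibenzyl 2-(2-oxoheptan-4-yl)malonate (racemic; not isolated) | CCCC(CC(C)=O)C(C(=O)OCc1ccccc1)C(=O)OCc1ccccc1 | intermediate
4 | benzyl 2-hydroxy-4-oxo-6-propylcyclohex-2-ene-1-carboxylate (racemic, trans-favoured at C1/C6) | CCCC1CC(=O)C=C(O)C1C(=O)OCc1ccccc1 | intermediate
5 | benzyl 3-bromo-2-hydroxy-4-oxo-6-propylcyclohex-2-ene-1-carboxylate (racemic; not isolated) | CCCC1CC(=O)C(Br)=C(O)C1C(=O)OCc1ccccc1 | intermediate
6 | benzyl 2,4-dihydroxy-6-propylbenzoate | CCCc1cc(O)cc(O)c1C(=O)OCc1ccccc1 | intermediate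
7 | benzyl 2-hydroxy-4-methoxy-6-propylbenzoate (not isolated) | CCCc1cc(OC)cc(O)c1C(=O)OCc1ccccc1 | intermediate
8 | benzyl 2,4-dimethoxy-6-propylbenzoate | CCCc1cc(OC)cc(OC)c1C(=O)OCc1ccccc1 | intermediate
9 | 2,4-dimethoxy-6-propylbenzoic acid | CCCc1cc(OC)cc(OC)c1C(=O)O | intermediate
10 | benzyl 3-diazo-2,4-dioxo-6-propylcyclohexane-1-carboxylate (racemic) | CCCC1CC(=O)C(=[N+]=[N-])C(=O)C1C(=O)OCc1ccccc1 | intermediate
11 | benzyl 3-[(2,4-dimethoxy-6-propylbenzoyl)oxy]-2-hydroxy-4-oxo-6-propylcyclohex-2-ene-1-carboxylate (racemic) | CCCC1CC(=O)C(OC(=O)c2c(CCC)cc(OC)cc2OC)=C(O)C1C(=O)OCc1ccccc1 | intermediate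
12 | benzyl 3-bromo-3-[(2,4-dimethoxy-6-propylbenzoyl)oxy]-2,4-dioxo-6-propylcyclohexane-1-carboxylate (diastereomer mixture; not isolated) | CCCC1CC(=O)C(Br)(OC(=O)c2c(CCC)cc(OC)cc2OC)C(=O)C1C(=O)OCc1ccccc1 | intermediate
13 | benzyl 3-[(2,4-dimethoxy-6-propylbenzoyl)oxy]-2,4-dihydroxy-6-propylbenzoate | CCCc1cc(OC)cc(OC)c1C(=O)Oc1c(O)cc(CCC)c(C(=O)OCc2ccccc2)c1O | intermediate
14 | 3-[(2,4-dimethoxy-6-propylbenzoyl)oxy]-2,4-dihydroxy-6-propylbenzoic acid (achiral) | CCCc1cc(OC)cc(OC)c1C(=O)Oc1c(O)cc(CCC)c(C(=O)O)c1O | target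

**Step count**
Total steps: 8. Longest linear sequence: 7 (steps 1, 2, 3, 4, 6, 7, 8).

**Steps most likely to fail, with fallbacks**

Step 7 (aromatisation of 11). Risk: bromo intermediate 12 may fragment by loss of the aroyl group to a trione, or bromine may end up on an arene. The fallback sets out from 11 and comes back at 13, and moves the functionalisation from C3 to C1. Double deprotonation of 11 with LiHMDS (2.2 equiv, THF, −78 °C) gives the enolate/C1-carbanion dianion, which PhSeBr selenenylates at C1 anti to the propyl group to give benzyl 3-[(2,4-dimethoxy-6-propylbenzoyl)oxy]-2-hydroxy-4-oxo-1-(phenylselanyl)-6-propylcyclohex-2-ene-1-carboxylate F1. Oxidation with H2O2 (CH2Cl2/pyridine, 0 °C) gives benzyl 3-[(2,4-dimethoxy-6-propylbenzoyl)oxy]-2-hydroxy-4-oxo-1-(phenylseleninyl)-6-propylcyclohex-2-ene-1-carboxylate F2, whose selenoxide syn-elimination towards H-6 gives the C1=C6 enedione, the keto tautomer of 13.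

Step 6 (carbenoid O–H insertion). Risk: Wolff ring contraction, carbonyl-ylide formation with the neighbouring ester, or sluggish insertion with the bulky acid. The fallback is the classical acyl-transfer route; it sets out from 6 (and uses 9) and comes back at target 14, replacing steps 5–8.
- Rieche formylation of 6 (Cl2CHOMe, TiCl4, CH2Cl2) at C3 gives benzyl 3-formyl-2,4-dihydroxy-6-propylbenzoate F3, separated from the 5-formyl isomer.
- BnBr/K2CO3/DMF gives benzyl 2,4-bis(benzyloxy)-3-formyl-6-propylbenzoate F4.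
- Baeyer–Villiger (Dakin-type) oxidation with mCPBA gives benzyl 2,4-bis(benzyloxy)-3-(formyloxy)-6-propylbenzoate F5, which is methanolysed (K2CO3, MeOH, 0 °C) to benzyl 2,4-bis(benzyloxy)-3-hydroxy-6-propylbenzoate F6.
- Acid 9 is activated with TFAA as 2,4-dimethoxy-6-propylbenzoic trifluoroacetic anhydride F7 and acylates F6 (toluene, rt) to benzyl 2,4-bis(benzyloxy)-3-[(2,4-dimethoxy-6-propylbenzoyl)oxy]-6-propylbenzoate F8.
- H2, Pd/C removes all three benzyl groups to give 14.

Step 2 (Br2/DMF aromatisation of 4). Risk: over-bromination of the resorcinol product or HBr cleavage of the benzyl ester. The fallback sets out from 2 and comes back at 6 with no oxidant: the carbon skeleton is assembled at the resorcinol oxidation level. Dibenzyl malonate 2 and hept-3-yn-2-one (NaH, THF, reflux) give by Michael addition dibenzyl 2-(2-oxohept-3-en-4-yl)malonate F9 (not isolated). This undergoes the same Claisen ring closure and tautomerises directly to 6.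

**Further compounds**
F1 | step 7 | benzyl 3-[(2,4-dimethoxy-6-propylbenzoyl)oxy]-2-hydroxy-4-oxo-1-(phenylselanyl)-6-propylcyclohex-2-ene-1-carboxylate | CCCC1CC(=O)C(OC(=O)c2c(CCC)cc(OC)cc2OC)=C(O)C1([Se]c1ccccc1)C(=O)OCc1ccccc1
F2 | step 7 | benzyl 3-[(2,4-dimethoxy-6-propylbenzoyl)oxy]-2-hydroxy-4-oxo-1-(phenylseleninyl)-6-propylcyclohex-2-ene-1-carboxylate | CCCC1CC(=O)C(OC(=O)c2c(CCC)cc(OC)cc2OC)=C(O)C1([Se](=O)c1ccccc1)C(=O)OCc1ccccc1
F3 | step 6 | benzyl 3-formyl-2,4-dihydroxy-6-propylbenzoate | CCCc1cc(O)c(C=O)c(O)c1C(=O)OCc1ccccc1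
F4 | step 6 | benzyl 2,4-bis(benzyloxy)-3-formyl-6-propylbenzoate | CCCc1cc(OCc2ccccc2)c(C=O)c(OCc2ccccc2)c1C(=O)OCc1ccccc1
F5 | step 6 | benzyl 2,4-bis(benzyloxy)-3-(formyloxy)-6-propylbenzoate | CCCc1cc(OCc2ccccc2)c(OC=O)c(OCc2ccccc2)c1C(=O)OCc1ccccc1
F6 | step 6 | benzyl 2,4-bis(benzyloxy)-3-hydroxy-6-propylbenzoate | CCCc1cc(OCc2ccccc2)c(O)c(OCc2ccccc2)c1C(=O)OCc1ccccc1
F7 | step 6 | 2,4-dimethoxy-6-propylbenzoic trifluoroacetic anhydride | CCCc1cc(OC)cc(OC)c1C(=O)OC(=O)C(F)(F)F
F8 | step 6 | benzyl 2,4-bis(benzyloxy)-3-[(2,4-dimethoxy-6-propylbenzoyl)oxy]-6-propylbenzoate | CCCc1cc(OC)cc(OC)c1C(=O)Oc1c(OCc2ccccc2)cc(CCC)c(C(=O)OCc2ccccc2)c1OCc1ccccc1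
F9 | step 2 | dibenzyl 2-(2-oxohept-3-en-4-yl)malonate (E/Z mixture) | CCCC(=CC(C)=O)C(C(=O)OCc1ccccc1)C(=O)OCc1ccccc1
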